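**Assumption:** the target SMILES has no stereocentre and no E/Z-defined alkene (the prenyl alkene carries two methyls), so the molecule is achiral and no stereocontrol is needed.

**Retrosynthetic overview**
1. C6–prenyl bond: made last by Stille coupling on the unprotected 6-iodo-isoflavone; the iodine is placed by 5-OH-directed iodination.
2. C3–aryl bond: not a Suzuki or deoxybenzoin disconnection. It is formed by a biomimetic oxidative 1,2-aryl shift of a 2'-hydroxychalcone (isoflavone-synthase logic).
3. Chalcone: Claisen–Schmidt condensation of a mono-MOM phloroacetophenone methyl ether with 2,4-bis(benzyloxy)benzaldehyde.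
4. Ring order: rings A and B are bought. The pyranone ring C is the only ring formed (step 3); C6 is functionalised afterwards.

**Route**

Step 1
Reactants: 1, 1-(2,6-dihydroxy-4-methoxyphenyl)ethanone; 2, chloromethyl methyl ether
Product: 3, 1-[2-hydroxy-4-methoxy-6-(methoxymethoxy)phenyl]ethanone
Conditions: MOMCl (1.1 equiv), i-Pr2NEt, CH2Cl2, 0 °C to rt
Reagents that add atoms: MOMCl, COCCl
Why: O-alkylation (MOM protection) of one of two equivalent phenols; it stops at the mono-ether because the remaining OH is locked in a strong hydrogen bond to the ketone.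

Step 2
Reactants: 3; 4, 2,4-bis(benzyloxy)benzaldehyde
Product: 5, (E)-3-[2,4-bis(benzyloxy)phenyl]-1-[2-hydroxy-4-methoxy-6-(methoxymethoxy)phenyl]prop-2-en-1-one
Conditions: KOH (50% aq), EtOH, rt, 24–48 h; AcOH quench
Reagents that add atoms: none beyond reactants 3 and 4 (aldehyde 4: O=Cc1ccc(OCc2ccccc2)cc1OCc1ccccc1)
Why: Claisen–Schmidt aldol condensation gives the E-chalcone; MOM and benzyl ethers are stable to base, and the 6'-OMOM group prevents flavanone formation on that side.

Step 3
Reactants: 5
Product: 7, 3-[2,4-bis(benzyloxy)phenyl]-5-hydroxy-7-methoxy-4H-chromen-4-one, formed via non-isolated acetal 6, 2-[2,4-bis(benzyloxy)phenyl]-1-[2-hydroxy-4-methoxy-6-(methoxymethoxy)phenyl]-3,3-dimethoxypropan-1-one (racemic; its stereocentre is destroyed on cyclisation)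
Conditions: (i) Tl(NO3)3·3H2O (1.2 equiv), MeOH/HC(OMe)3, rt; (ii) 10% aq HCl, MeOH/THF, 60 °C, one pot
Reagents that add atoms: none remain in 7 (methanol, CO, supplies the two OMe groups of transient 6, which are lost again as MeOH)
Why: Tl(III)-mediated oxidative 1,2-aryl migration of a 2'-hydroxychalcone (oxythallation at the β-carbon, then shift of the electron-rich 2,4-dialkoxyphenyl group to the α-carbon) gives acetal 6. Acid then removes the MOM group and cyclodehydrates to the chromone; after MOM loss the A ring is symmetric, so closure through either phenol gives the same 5-hydroxy-7-methoxy isomer, and benzyl ethers survive dilute HCl.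

Step 4
Reactants: 7; 8, benzyltrimethylammonium dichloroiodate
Product: 9, 3-[2,4-bis(benzyloxy)phenyl]-5-hydroxy-6-iodo-7-methoxy-4H-chromen-4-one
Conditions: BnNMe3·ICl2 (1.05 equiv), CaCO3, CH2Cl2/MeOH, rt
Reagents that add atoms: BnNMe3·ICl2, C[N+](C)(C)Cc1ccccc1.Cl[I-]Cl (delivers I)
Why: electrophilic aromatic iodination; this reagent is known to iodinate 5-hydroxy-7-alkoxychromones at C6 (ortho to the free phenol, between OH and OMe). Under these base-buffered, Lewis-acid-free conditions phenols react much faster than aryl ethers, which should spare the dibenzyloxy B ring.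

Step 5
Reactants: 9
Product: 10, 3-(2,4-dihydroxyphenyl)-5-hydroxy-6-iodo-7-methoxy-4H-chromen-4-one
Conditions: BCl3 (1 M in CH2Cl2, 6 equiv), C6HMe5 (6 equiv), CH2Cl2, −78 to −20 °C; MeOH quench
Reagents that add atoms: none
Why: Lewis-acid debenzylation with pentamethylbenzene as benzyl-cation scavenger; the non-chelated 7-OMe and the C–I bond survive BCl3 at low temperature. The benzyls are removed before the prenyl group is present, so no acid or hydrogenolysis ever touches the prenyl alkene.

Step 6
Reactants: 10; 11, tributyl(3-methylbut-2-en-1-yl)stannane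
Product: 12, 7-O-methylluteone, 3-(2,4-dihydroxyphenyl)-5-hydroxy-7-methoxy-6-(3-methylbut-2-en-1-yl)-4H-chromen-4-one
Conditions: Pd(PPh3)4 (10 mol %), 11 (1.5 equiv), degassed DMF, 90 °C; aq KF work-up
Reagents that add atoms: prenyltributylstannane, CCCC[Sn](CCCC)(CCCC)CC=C(C)C (delivers the prenyl group)
Why: Stille (Migita–Kosugi–Stille) coupling under neutral conditions tolerates the three free phenols and the chromone. Reductive elimination from the aryl–Pd–prenyl intermediate at the unsubstituted allyl terminus gives the linear prenyl arene, and the di-ortho-substituted aryl group further disfavours the branched isomer.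

**Compound list**
1 | 1-(2,6-dihydroxy-4-methoxyphenyl)ethanone | CC(=O)c1c(O)cc(OC)cc1O | starting material
2 | chloromethyl methyl ether (MOMCl) | COCCl | starting material (reagent)
3 | 1-[2-hydroxy-4-methoxy-6-(methoxymethoxy)phenyl]ethanone | COCOc1cc(OC)cc(O)c1C(C)=O | intermediate
4 | 2,4-bis(benzyloxy)benzaldehyde | O=Cc1ccc(OCc2ccccc2)cc1OCc1ccccc1 | starting material
5 | (E)-chalcone | COCOc1cc(OC)cc(O)c1C(=O)/C=C/c1ccc(OCc2ccccc2)cc1OCc1ccccc1 | intermediate
6 | 3,3-dimethoxy-1,2-diarylpropan-1-one acetal (racemic, not isolated) | COCOc1cc(OC)cc(O)c1C(=O)C(C(OC)OC)c1ccc(OCc2ccccc2)cc1OCc1ccccc1 | intermediate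
7 | 2',4'-bis(benzyloxy)-5-hydroxy-7-methoxyisoflavone | COc1cc2occ(-c3ccc(OCc4ccccc4)cc3OCc3ccccc3)c(=O)c2c(O)c1 | intermediate
8 | benzyltrimethylammonium dichloroiodate | C[N+](C)(C)Cc1ccccc1.Cl[I-]Cl | starting material (reagent)
9 | 2',4'-bis(benzyloxy)-5-hydroxy-6-iodo-7-methoxyisoflavone | COc1cc2occ(-c3ccc(OCc4ccccc4)cc3OCc3ccccc3)c(=O)c2c(O)c1I | intermediate
10 | 5,2',4'-trihydroxy-6-iodo-7-methoxyisoflavone | COc1cc2occ(-c3ccc(O)cc3O)c(=O)c2c(O)c1I | intermediate
11 | tributyl(3-methylbut-2-en-1-yl)stannane | CCCC[Sn](CCCC)(CCCC)CC=C(C)C | starting material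
12 | 7-O-methylluteone | COc1cc2occ(-c3ccc(O)cc3O)c(=O)c2c(O)c1CC=C(C)C | target

**Totals**
Total steps: 6 (step 3 is a one-pot, two-stage operation). Longest linear sequence: 6 (1 → 3 → 5 → 7 → 9 → 10 → 12).

**Three steps most likely to fail, with fallbacks**
1. Step 6 (Stille prenylation of a hindered, unprotected iodophenol): risks are protodeiodination, slow coupling and some branched isomer. Fallback: transfer a plain allyl group instead (allylSnBu3 or allyl-Bpin, no linear/branched ambiguity), then build the prenyl terminus by olefin cross-metathesis with 2-methyl-2-butene (Grubbs II).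
2. Step 4 (iodination selectivity, C6 versus C8 and versus the dibenzyloxy B ring): Fallback: drop halogenation. O-allylate the 5-OH of 7 (allyl bromide, K2CO3, DMF) and run an aromatic Claisen rearrangement, where C6 is the only open ortho carbon. Then debenzylate with BCl3 and convert the 6-allyl group to prenyl by cross-metathesis with 2-methyl-2-butene.
3. Step 3 (Tl(III) oxidative aryl shift: over-oxidation of the electron-rich rings or premature flavanone formation): Fallback: abandon the migration and make the C3–aryl bond by cross-coupling. Convert 3 to its enaminone (DMF-DMA), then to the 3-iodochromone (I2), couple with 2,4-bis(benzyloxy)phenylboronic acid (Suzuki), and remove the MOM group with acid to reach 7.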